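(The numbers are made up; the flask was simulated.)

I count turnovers.

all flasks: starting material 2.0 mM; partner 2.20 mM; second reagent 1.00 mM; time 15 s
- north: temperature 80 °C
- north-west: temperature 20 °C
- south-east: temperature 50 °C

1. which flask leads in amount of intermediate, in percent of the starting material charged ("all alike" within 1.5 percentage points) (north / north-west / south-east / all alike)
2. how much intermediate is there at the end, in percent of the starting material charged: north
3. how much intermediate is there at the end, in percent of the starting material charged: north-west
4. how much intermediate is there at the end, in percent of the starting material charged: south-east

- the list of constants is for 80 °C, to be carried to other temperatures by the activation energies and enthalpies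

    second reagent ⇌ dormant form (K1 = 0.85, k1 = 0.33 s⁻¹, Ea1 = 82.0 kJ mol⁻¹, ΔH1 = −9.00 kJ mol⁻¹)
    intermediate → decomposed reagent (k2 = 0.16 s⁻¹, Ea2 = 89.0 kJ mol⁻¹)
    intermediate → side product B (k3 = 0.54 s⁻¹, Ea3 = 84.0 kJ mol⁻¹)
    second reagent + intermediate → target (k4 = 150 M⁻¹ s⁻¹, Ea4 = 53.0 kJ mol⁻¹)
    starting material + second reagent → side product A (k5 = 1400 M⁻¹ s⁻¹, Ea5 = 40.0 kJ mol⁻¹)
    starting material + partner → intermediate (k6 = 230 M⁻¹ s⁻¹, Ea6 = 57.0 kJ mol⁻¹)
    (constants at 80 °C)

In each flask the partner turns starting material into intermediate and the second reagent turns it into side product A, while intermediate decays by itself to decomposed reagent and side product B. With [partner] held at its charge, the first of these is pseudo-first-order, so I carry the partner count: the rate constant at the flask's temperature, times [partner], times the time, which is the number of turnovers that route gets in the run. For south-east it is 1.25. The north count is 7.59 and the north-west count is 0.143. The matching loss count for intermediate, both decay steps together, is 10.5 in north, 0.0281 in north-west and 0.713 in south-east.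

As a first pass I let the second reagent take its whole charge at once, which leaves a pool of half the starting material. That pool then passes through two consecutive first-order steps, so the intermediate's share of the pool is m/(n−m) times (exp(−m) − exp(−n)), with m the partner count and n the loss count. This gives 0.0623 % in north, 6.56 % in north-west and 23.7 % in south-east.

The weak link is "at once", so I count the second reagent's turnovers too, as its rate constant times its charge times the time. They are 21.0 in north and 5.93 in south-east, which is fast enough for the first pass. In north-west the count is 1.29, so there the pool lies between the charge and the first-pass pool for most of the run. Taking the midpoint raises north-west to 9.84 %. I commit to these figures, with south-east ahead.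

The forecast also puts south-east ahead. It gives 0.32 % in north (range 0.2 % to 0.5 %), 9 % in north-west (8.3 % to 9.7 %) and 22.3 % in south-east (20 % to 24.5 %), on the ground, for south-east, that “Hand stepping shows intermediate plateauing”. My figures differ from it in each flask.

The flasks hold 0.200 % in north, 8.88 % in north-west and 22.6 % in south-east, so south-east leads.

South-east's partner count of 1.25 is close to one turnover, and at the asked time intermediate in south-east is made at 0.887 of the rate at which it reacts away, so it is past its top. North-west's count of 0.143 describes a run cut short. Left until 150 s, north-west holds 29.5 % against 8.88 % at the asked time, a difference of 21 percentage points, and the time allowed is the largest single effect among those tried there. Its count by then is 1.43, near south-east's.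

A neighbour of south-east is charged with 8.8 mM of partner, which lifts the partner count to 5.01 while the loss count stays 0.713, and the same pool gives 28.2 %. The computed flask holds 32.1 %.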